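**Retrosynthetic overview** (each half numbered as a 1H-isochromene: O2, C1, C3, C4, C4a, C5–C8, C8a)
1. Last C–C bond: Knoevenagel condensation of the C5 methylene of a dione half A with the enal of a carbinol half B; both halves derive from one bicyclic 6,8-dione, so every ring-forming step is run once.
2. Half B: C6 carbinol by 1,2-induced Luche reduction of the C6 ketone; pyran ring (O2–C3 bond) by 6-endo-dig hydroalkoxylation of an enynol, closed after the carbocycle.
3. Key disconnection C5–C6 of the carbocycle: the γ-carbon of a cross-conjugated dienolate closes onto the lactone carbonyl of a lactic-acid-derived 2-tert-butyl-1,3-dioxolan-4-one, which falls apart in the same flask (loss of pivaldehyde) and hands the freed C7 alkoxide to the orsellinoyl chloride.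
4. Enabling feature: in the carbocycle C7 is a fully substituted, non-enolizable carbinol carbon between C6 and the C8 ketone, and C5 is the γ-carbon of the C8=O/C8a=C4a enone, so C5–C6 is a vinylogous 1,3-dicarbonyl (Dieckmann) bond; C6, C7 and the C7 methyl are the three carbons of (R)-lactic acid.
5. Order of rings: dioxolanone (temporary) → carbocycle (key step) → pyran → union of the halves; the acyclic precursor is assembled from the dioxolanone, but-2-ynal, formaldehyde and a pentenynol.

Key step: step 9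

Assumption: but-2-ynal and (E)-pent-2-en-4-yn-1-ol are taken as purchasable; the 6,8-diones are drawn as diketo tautomers.

Step 1
Reactants: 1 (R)-lactic acid; 2 pivaldehyde
Product: 3 (2R,5R)-2-tert-butyl-5-methyl-1,3-dioxolan-4-one (cis)
Conditions: cat. TsOH·H2O, cat. H2SO4, pentane, reflux, water separator; crystallization from pentane at −78 °C
Reagents that add atoms: none
Why: Acid-catalysed acetalization of the α-hydroxy acid should give the dioxolanone with the new acetal stereocenter cis to the methyl group (thermodynamic preference, purified by crystallization), so that the acetal carbon holds the stereochemical information while C5 is later planarized (self-regeneration of stereocentres).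

Step 2
Reactants: 3 (2R,5R)-2-tert-butyl-5-methyl-1,3-dioxolan-4-one; 4 but-2-ynal
Product: 5 (2R,5S)-2-tert-butyl-5-(1-hydroxybut-2-yn-1-yl)-5-methyl-1,3-dioxolan-4-one (both carbinol epimers)
Conditions: LiN(iPr)2, THF, −78 °C; then 4; aq. NH4Cl
Reagents that add atoms: none
Why: Aldol addition of the lithium enolate should occur anti to the tert-butyl group, which sets the quaternary center (the later C7) with the new carbon in the place of the former hydrogen, while the carbinol center forms without control and is removed in step 3.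

Step 3
Reactants: 5 (2R,5S)-2-tert-butyl-5-(1-hydroxybut-2-yn-1-yl)-5-methyl-1,3-dioxolan-4-one
Product: 6 (2R,5S)-5-(but-2-ynoyl)-2-tert-butyl-5-methyl-1,3-dioxolan-4-one
Conditions: Dess–Martin periodinane, CH2Cl2, 25 °C
Reagents that add atoms: none
Why: Dess–Martin oxidation of the propargylic alcohol should give the ynone under neutral conditions that leave the acetal lactone and the non-enolizable quaternary center untouched.

Step 4
Reactants: 6 (2R,5S)-5-(but-2-ynoyl)-2-tert-butyl-5-methyl-1,3-dioxolan-4-one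
Product: 8 (2R,5S)-2-tert-butyl-5-{3-iodo-2-[(triethylsilyloxy)methyl]but-2-enoyl}-5-methyl-1,3-dioxolan-4-one (mixture of alkene isomers), via iodomagnesium alkoxide of the iodo-aldol adduct 7 (not isolated)
Conditions: MgI2, monomeric CH2O (THF solution), CH2Cl2, 0 °C; then 2,6-lutidine, Et3SiOTf, −78 to 0 °C
Reagents that add atoms: magnesium iodide, [Mg+2].[I-].[I-]; formaldehyde, C=O; triethylsilyl trifluoromethanesulfonate, CC[Si](CC)(CC)OS(=O)(=O)C(F)(F)F
Why: Iodo-aldol (halo Morita–Baylis–Hillman-type) three-component coupling, in which iodide adds to the β-carbon of the magnesium-chelated ynone and the β-iodo allenolate is trapped at its α-carbon by formaldehyde; silylation of the alkoxide in the flask keeps it from opening the activated lactone, and the alkene geometry is irrelevant because this alkene later passes through a dienolate.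

Step 5
Reactants: 9 (E)-pent-2-en-4-yn-1-ol
Product: 10 (E)-triethyl(pent-2-en-4-yn-1-yloxy)silane
Conditions: Et3SiCl, imidazole, CH2Cl2, 0 °C
Reagents that add atoms: chlorotriethylsilane, CC[Si](CC)(CC)Cl
Why: Standard silylation of the primary alcohol.

Step 6
Reactants: 8 (2R,5S)-2-tert-butyl-5-{3-iodo-2-[(triethylsilyloxy)methyl]but-2-enoyl}-5-methyl-1,3-dioxolan-4-one; 10 (E)-triethyl(pent-2-en-4-yn-1-yloxy)silane
Product: 11 (2R,5S)-2-tert-butyl-5-methyl-5-{(6E)-3-methyl-2-[(triethylsilyloxy)methyl]-8-(triethylsilyloxy)octa-2,6-dien-4-ynoyl}-1,3-dioxolan-4-one (mixture of 2-ene isomers)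
Conditions: PdCl2(PPh3)2 (3 mol %), CuI (6 mol %), Et3N, THF, 25 °C
Reagents that add atoms: none
Why: Sonogashira coupling of the β-iodo enone, an activated vinyl iodide, with the terminal enyne should proceed under mild tertiary-amine conditions that the lactone tolerates.

Step 7
Reactants: 12 orsellinic acid (2,4-dihydroxy-6-methylbenzoic acid)
Product: 13 tert-butyldimethylsilyl 2,4-bis[(tert-butyldimethylsilyl)oxy]-6-methylbenzoate
Conditions: tBuMe2SiCl (3.3 equiv), imidazole, DMF, 25 °C
Reagents that add atoms: tert-butylchlorodimethylsilane, CC(C)(C)[Si](C)(C)Cl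
Why: Exhaustive silylation of both phenols and the carboxylic acid.

Step 8
Reactants: 13 tert-butyldimethylsilyl 2,4-bis[(tert-butyldimethylsilyl)oxy]-6-methylbenzoate
Product: 14 2,4-bis[(tert-butyldimethylsilyl)oxy]-6-methylbenzoyl chloride
Conditions: (COCl)2, cat. DMF, CH2Cl2, 0 to 25 °C
Reagents that add atoms: oxalyl chloride, ClC(=O)C(=O)Cl
Why: The silyl ester should be converted to the acid chloride by the Vilsmeier-type chloroiminium reagent under neutral conditions that spare the aryl silyl ethers.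

Step 9
Reactants: 11 (2R,5S)-2-tert-butyl-5-methyl-5-{(6E)-3-methyl-2-[(triethylsilyloxy)methyl]-8-(triethylsilyloxy)octa-2,6-dien-4-ynoyl}-1,3-dioxolan-4-one; 14 2,4-bis[(tert-butyldimethylsilyl)oxy]-6-methylbenzoyl chloride
Product: 16 (1R)-1-methyl-2,6-dioxo-3-[(triethylsilyloxy)methyl]-4-[(E)-5-(triethylsilyloxy)pent-3-en-1-ynyl]cyclohex-3-en-1-yl 2,4-bis[(tert-butyldimethylsilyl)oxy]-6-methylbenzoate, via dipotassium salt of the hydroxy dione 15 (not isolated)
Conditions: KN(SiMe3)2 (2.2 equiv), THF, −78 to −20 °C; then 14, −78 to 0 °C; AcOH quench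
Reagents that add atoms: none
Why: KN(SiMe3)2 should remove a proton from the methyl group on the enone β-carbon (the later C5, γ to the C8 ketone; C7 carries no hydrogen), and the cross-conjugated dienolate, which equilibrates by proton exchange until C7 and C4a are cis on the enolate double bond, attacks the acetal-activated lactone carbonyl (C6) through its γ-carbon in a 6-(enolendo)-exo-trig closure, the α-carbon being unable to reach because it would form a four-membered ring. The tetrahedral intermediate expels the acetal oxygen, the hemiacetal alkoxide loses pivaldehyde and the product dione is deprotonated at once, which makes the closure irreversible and leaves salt 15 (C7 alkoxide plus the enolate spanning C6, C5 and C8). The closest known reaction types are the Claisen/Dieckmann condensation of enolates with 1,3-dioxolan-4-ones and the γ-acylation of extended dienolates. No new stereocenter is formed: C7 keeps the configuration fixed in step 2 because it is never enolizable, and C6 of half B is set later in step 13. Acid chloride 14 then acylates the salt, and an enol ester formed first at O6 is expected to pass its acyl group to the neighbouring C7 alkoxide through a five-membered orthoester-like transition state, because this trades a tertiary alkoxide for the much weaker base, the dione enolate, so the ester should end on O7. The selectivities needed are γ- over α-carbon attack (secured by ring size), ring closure over attack of the base on the lactone (secured by the non-nucleophilic amide base) and O7 over O6 acylation (secured by the acyl transfer under anionic conditions).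

Step 10
Reactants: 16 (1R)-1-methyl-2,6-dioxo-3-[(triethylsilyloxy)methyl]-4-[(E)-5-(triethylsilyloxy)pent-3-en-1-ynyl]cyclohex-3-en-1-yl 2,4-bis[(tert-butyldimethylsilyl)oxy]-6-methylbenzoate
Product: 17 (1R)-3-(hydroxymethyl)-4-[(E)-5-hydroxypent-3-en-1-ynyl]-1-methyl-2,6-dioxocyclohex-3-en-1-yl 2,4-bis[(tert-butyldimethylsilyl)oxy]-6-methylbenzoate
Conditions: AcOH/THF/H2O (3:1:1), 25 °C
Reagents that add atoms: none
Why: Mild acidic hydrolysis should cleave the two primary alkyl triethylsilyl ethers while the aryl tert-butyldimethylsilyl ethers, which are stable to acid, remain.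

Step 11
Reactants: 17 (1R)-3-(hydroxymethyl)-4-[(E)-5-hydroxypent-3-en-1-ynyl]-1-methyl-2,6-dioxocyclohex-3-en-1-yl 2,4-bis[(tert-butyldimethylsilyl)oxy]-6-methylbenzoate
Product: 18 (7R)-3-[(E)-3-hydroxyprop-1-enyl]-7-methyl-6,8-dioxo-5,6,7,8-tetrahydro-1H-isochromen-7-yl 2,4-bis[(tert-butyldimethylsilyl)oxy]-6-methylbenzoate
Conditions: Ph3PAuNTf2 (5 mol %), CH2Cl2, 25 °C
Reagents that add atoms: none
Why: π-Acid-catalysed 6-endo-dig hydroalkoxylation, in which the primary C1 hydroxyl should attack the gold-activated alkyne at C3, the carbon made electrophilic by conjugation with the C8 enone and bearing the cation-stabilizing vinyl group, to close the 2H-pyran ring.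

Step 12
Reactants: 18 (7R)-3-[(E)-3-hydroxyprop-1-enyl]-7-methyl-6,8-dioxo-5,6,7,8-tetrahydro-1H-isochromen-7-yl 2,4-bis[(tert-butyldimethylsilyl)oxy]-6-methylbenzoate
Product: 19 (7R)-3-[(E)-3-acetoxyprop-1-enyl]-7-methyl-6,8-dioxo-5,6,7,8-tetrahydro-1H-isochromen-7-yl 2,4-bis[(tert-butyldimethylsilyl)oxy]-6-methylbenzoate (half A)
Conditions: Ac2O (1.1 equiv), pyridine, CH2Cl2, 0 °C
Reagents that add atoms: acetic anhydride, CC(=O)OC(C)=O
Why: Acetylation of the unhindered primary allylic alcohol, the only free hydroxyl group.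

Step 13
Reactants: 18 (7R)-3-[(E)-3-hydroxyprop-1-enyl]-7-methyl-6,8-dioxo-5,6,7,8-tetrahydro-1H-isochromen-7-yl 2,4-bis[(tert-butyldimethylsilyl)oxy]-6-methylbenzoate
Product: 20 (6R,7R)-6-hydroxy-3-[(E)-3-hydroxyprop-1-enyl]-7-methyl-8-oxo-5,6,7,8-tetrahydro-1H-isochromen-7-yl 2,4-bis[(tert-butyldimethylsilyl)oxy]-6-methylbenzoate
Conditions: NaBH4, CeCl3·7H2O, MeOH/THF, −78 °C
Reagents that add atoms: none
Why: Luche reduction should touch only the saturated C6 ketone, the C8 carbonyl being a deactivated doubly vinylogous ester, and hydride should be delivered anti to the C7–O bond of the bulky acyloxy group (polar Felkin–Anh, 1,2-induction from C7), which places the new hydroxyl cis to the ester and makes C6 the R center.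

Step 14
Reactants: 20 (6R,7R)-6-hydroxy-3-[(E)-3-hydroxyprop-1-enyl]-7-methyl-8-oxo-5,6,7,8-tetrahydro-1H-isochromen-7-yl 2,4-bis[(tert-butyldimethylsilyl)oxy]-6-methylbenzoate
Product: 21 (6R,7R)-6-hydroxy-7-methyl-8-oxo-3-[(E)-3-oxoprop-1-enyl]-5,6,7,8-tetrahydro-1H-isochromen-7-yl 2,4-bis[(tert-butyldimethylsilyl)oxy]-6-methylbenzoate (half B)
Conditions: MnO2, CH2Cl2, 25 °C
Reagents that add atoms: none
Why: MnO2 should oxidize the allylic primary alcohol to the enal and leave the non-allylic C6 carbinol untouched.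

Step 15
Reactants: 19 half A acetate dione; 21 half B enal
Product: 22 tetrakis(tert-butyldimethylsilyl) ether of the target (all four phenols silylated)
Conditions: ethylenediammonium diacetate (10 mol %), CH2Cl2, 4 Å molecular sieves, 25 °C
Reagents that add atoms: none
Why: Knoevenagel condensation between the doubly activated C5 methylene of 19 (α to the C6 ketone and vinylogous to the C8 ketone) and the enal of 21, whose own C5 methylene is not activated, should give the cross-conjugated trienone with the thermodynamically preferred geometry in which the chain lies on the C6 carbonyl side, away from C4–H.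

Step 16
Reactants: 22 tetrakis(tert-butyldimethylsilyl) ether of the target
Product: 23 CNP0239166.2 (target)
Conditions: HF·pyridine, pyridine, THF, 0 °C
Reagents that add atoms: none
Why: Buffered fluoride should remove the four aryl silyl ethers under mildly acidic conditions that spare the allylic acetate and suppress acyl migration to the neighbouring C6 hydroxyl.

**Compound list**
1 | (R)-lactic acid | C[C@@H](O)C(=O)O | starting material
2 | pivaldehyde | CC(C)(C)C=O | starting material
3 | (2R,5R)-2-tert-butyl-5-methyl-1,3-dioxolan-4-one | C[C@H]1O[C@@H](C(C)(C)C)OC1=O | intermediate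
4 | but-2-ynal | CC#CC=O | starting material
5 | (2R,5S)-2-tert-butyl-5-(1-hydroxybut-2-yn-1-yl)-5-methyl-1,3-dioxolan-4-one (carbinol epimers) | C[C@@]1(C(O)C#CC)O[C@@H](C(C)(C)C)OC1=O | intermediate
6 | (2R,5S)-5-(but-2-ynoyl)-2-tert-butyl-5-methyl-1,3-dioxolan-4-one | C[C@@]1(C(=O)C#CC)O[C@@H](C(C)(C)C)OC1=O | intermediate
7 | iodomagnesium alkoxide of (2R,5S)-2-tert-butyl-5-[2-(hydroxymethyl)-3-iodobut-2-enoyl]-5-methyl-1,3-dioxolan-4-one | C[C@@]1(C(=O)C(C[O-])=C(C)I)O[C@@H](C(C)(C)C)OC1=O.[Mg+2].[I-] | intermediate (not isolated)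
8 | (2R,5S)-2-tert-butyl-5-{3-iodo-2-[(triethylsilyloxy)methyl]but-2-enoyl}-5-methyl-1,3-dioxolan-4-one | C[C@@]1(C(=O)C(CO[Si](CC)(CC)CC)=C(C)I)O[C@@H](C(C)(C)C)OC1=O | intermediate
9 | (E)-pent-2-en-4-yn-1-ol | C#C/C=C/CO | starting material
10 | (E)-triethyl(pent-2-en-4-yn-1-yloxy)silane | C#C/C=C/CO[Si](CC)(CC)CC | intermediate
11 | (2R,5S)-2-tert-butyl-5-methyl-5-{(6E)-3-methyl-2-[(triethylsilyloxy)methyl]-8-(triethylsilyloxy)octa-2,6-dien-4-ynoyl}-1,3-dioxolan-4-one | C[C@@]1(C(=O)C(CO[Si](CC)(CC)CC)=C(C)C#C/C=C/CO[Si](CC)(CC)CC)O[C@@H](C(C)(C)C)OC1=O | intermediate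
12 | orsellinic acid | Cc1cc(O)cc(O)c1C(=O)O | starting material
13 | tert-butyldimethylsilyl 2,4-bis[(tert-butyldimethylsilyl)oxy]-6-methylbenzoate | Cc1cc(O[Si](C)(C)C(C)(C)C)cc(O[Si](C)(C)C(C)(C)C)c1C(=O)O[Si](C)(C)C(C)(C)C | intermediate
14 | 2,4-bis[(tert-butyldimethylsilyl)oxy]-6-methylbenzoyl chloride | Cc1cc(O[Si](C)(C)C(C)(C)C)cc(O[Si](C)(C)C(C)(C)C)c1C(=O)Cl | intermediate
15 | dipotassium salt of (R)-2-hydroxy-2-methyl-4-[(triethylsilyloxy)methyl]-5-[(E)-5-(triethylsilyloxy)pent-3-en-1-ynyl]cyclohex-4-ene-1,3-dione (C2 alkoxide and dione enolate) | C[C@@]1([O-])C([O-])=CC(C#C/C=C/CO[Si](CC)(CC)CC)=C(CO[Si](CC)(CC)CC)C1=O.[K+].[K+] | intermediate (not isolated)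
16 | (1R)-1-methyl-2,6-dioxo-3-[(triethylsilyloxy)methyl]-4-[(E)-5-(triethylsilyloxy)pent-3-en-1-ynyl]cyclohex-3-en-1-yl 2,4-bis[(tert-butyldimethylsilyl)oxy]-6-methylbenzoate | C[C@@]1(OC(=O)c2c(C)cc(O[Si](C)(C)C(C)(C)C)cc2O[Si](C)(C)C(C)(C)C)C(=O)CC(C#C/C=C/CO[Si](CC)(CC)CC)=C(CO[Si](CC)(CC)CC)C1=O | intermediate
17 | (1R)-3-(hydroxymethyl)-4-[(E)-5-hydroxypent-3-en-1-ynyl]-1-methyl-2,6-dioxocyclohex-3-en-1-yl 2,4-bis[(tert-butyldimethylsilyl)oxy]-6-methylbenzoate | C[C@@]1(OC(=O)c2c(C)cc(O[Si](C)(C)C(C)(C)C)cc2O[Si](C)(C)C(C)(C)C)C(=O)CC(C#C/C=C/CO)=C(CO)C1=O | intermediate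
18 | (7R)-3-[(E)-3-hydroxyprop-1-enyl]-7-methyl-6,8-dioxo-5,6,7,8-tetrahydro-1H-isochromen-7-yl 2,4-bis[(tert-butyldimethylsilyl)oxy]-6-methylbenzoate | OC/C=C/C1=CC2=C(CO1)C(=O)[C@](C)(OC(=O)c1c(C)cc(O[Si](C)(C)C(C)(C)C)cc1O[Si](C)(C)C(C)(C)C)C(=O)C2 | intermediate
19 | (7R)-3-[(E)-3-acetoxyprop-1-enyl]-7-methyl-6,8-dioxo-5,6,7,8-tetrahydro-1H-isochromen-7-yl 2,4-bis[(tert-butyldimethylsilyl)oxy]-6-methylbenzoate (half A) | CC(=O)OC/C=C/C1=CC2=C(CO1)C(=O)[C@](C)(OC(=O)c1c(C)cc(O[Si](C)(C)C(C)(C)C)cc1O[Si](C)(C)C(C)(C)C)C(=O)C2 | intermediate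
20 | (6R,7R)-6-hydroxy-3-[(E)-3-hydroxyprop-1-enyl]-7-methyl-8-oxo-5,6,7,8-tetrahydro-1H-isochromen-7-yl 2,4-bis[(tert-butyldimethylsilyl)oxy]-6-methylbenzoate | OC/C=C/C1=CC2=C(CO1)C(=O)[C@](C)(OC(=O)c1c(C)cc(O[Si](C)(C)C(C)(C)C)cc1O[Si](C)(C)C(C)(C)C)[C@H](O)C2 | intermediate
21 | (6R,7R)-6-hydroxy-7-methyl-8-oxo-3-[(E)-3-oxoprop-1-enyl]-5,6,7,8-tetrahydro-1H-isochromen-7-yl 2,4-bis[(tert-butyldimethylsilyl)oxy]-6-methylbenzoate (half B) | O=C/C=C/C1=CC2=C(CO1)C(=O)[C@](C)(OC(=O)c1c(C)cc(O[Si](C)(C)C(C)(C)C)cc1O[Si](C)(C)C(C)(C)C)[C@H](O)C2 | intermediate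
22 | tetrakis(tert-butyldimethylsilyl) ether of the target (half A joined through its (5Z)-ylidene carbon and an (E)-propenylidene chain to C3 of half B) | CC(=O)OC/C=C/C1=CC2=C(CO1)C(=O)[C@](C)(OC(=O)c1c(C)cc(O[Si](C)(C)C(C)(C)C)cc1O[Si](C)(C)C(C)(C)C)C(=O)/C2=C\C=C\C1=CC2=C(CO1)C(=O)[C@](C)(OC(=O)c1c(C)cc(O[Si](C)(C)C(C)(C)C)cc1O[Si](C)(C)C(C)(C)C)[C@H](O)C2 | intermediate
23 | CNP0239166.2: (7R)-3-[(E)-3-acetoxyprop-1-enyl]-7-methyl-6,8-dioxo-7-(orsellinoyloxy)-1H-isochromene whose C5 carries the (5Z)-ylidene, (E)-propenylidene chain ending at C3 of (6R,7R)-6-hydroxy-7-methyl-8-oxo-7-(orsellinoyloxy)-5,6,7,8-tetrahydro-1H-isochromene | CC(=O)OC/C=C/C1=CC2=C(CO1)C(=O)[C@](C)(OC(=O)c1c(C)cc(O)cc1O)C(=O)/C2=C\C=C\C1=CC2=C(CO1)C(=O)[C@](C)(OC(=O)c1c(C)cc(O)cc1O)[C@H](O)C2 | target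

**Step count and risks**
Total step count: 16. Longest linear sequence: 12 steps (steps 1, 2, 3, 4, 6, 9, 10, 11, 13, 14, 15, 16).

Steps most likely to fail:

1. Step 9. The base or the liberated alkoxide may attack the acetal-activated lactone or the C8 ketone (retro-Claisen cleavage at the quaternary carbon) faster than the γ-carbon closes the ring. The released pivaldehyde may add to the dione enolate. The acyl group may stay on the enol oxygen instead of moving to O7. The fallback sets out from 11 and closes the same C5–C6 bond at the aldehyde oxidation level under Lewis-acidic conditions. iBu2AlH (CH2Cl2, −78 °C) reduces both the lactone and the ketone to the lactol allylic alcohol F1. MnO2 reoxidizes only the allylic alcohol to the keto lactol F2, and Ac2O/pyridine gives the anomeric acetate F3. Me3SiOTf/Et3N forms the silyl dienol ether, and a further portion of Me3SiOTf ionizes the acetate, so that the γ-carbon adds to the dioxolanyl oxocarbenium ion (intramolecular vinylogous Mukaiyama addition) to give the cis-fused bicyclic acetal F4, with C6 fixed by the ring fusion. Me2BBr (CH2Cl2, −78 °C) cleaves the pivaldehyde acetal to the cis-diol F5. Dess–Martin periodinane oxidizes its secondary alcohol to the hydroxy dione F6. Its dipotassium salt (15, from KN(SiMe3)2) is acylated with 14 as in step 9, and the route is rejoined at 16.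

2. Step 11. The hydroxyl group may attack the proximal alkyne carbon (5-exo-dig), which would lead to an alkylidene dihydrofuran and then a furan instead of the pyran. The fallback sets out from 16 and returns at 18. Gold-catalysed hydration (Ph3PAuNTf2, wet 1,4-dioxane) is an intermolecular addition without ring-size bias. It should place the new carbonyl oxygen on the alkyne carbon remote from the enone, to give the triketone F9. AcOH/THF/H2O with cat. TsOH then removes both triethylsilyl groups, and the freed C1 hydroxyl condenses with the new C3 ketone (hemiketal, loss of water) to give 18.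

3. Step 4. Conjugate addition of iodide to the β-methyl ynone may be slow, and the primary alkoxide may open the activated lactone before it is silylated. The fallback sets out from 6 (with 10) and returns at 11. I2 (CH2Cl2, 25 °C) adds anti across the alkyne to give the (E)-diiodo enone F7. Its β-iodide, the more reactive site for oxidative addition, is coupled with 10 under the conditions of step 6 to give the α-iodo enynone F8. Stille coupling with Bu3SnCH2OSiEt3 (Pd(PPh3)4, CuI, DMF, 60 °C) then installs the silyloxymethyl group and gives 11 as one alkene isomer.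

**Further compounds**
F1 | step 9 | lactol allylic alcohol from reduction of both carbonyl groups of 11 (diastereomer mixture) | C[C@@]1(C(O)C(CO[Si](CC)(CC)CC)=C(C)C#C/C=C/CO[Si](CC)(CC)CC)O[C@@H](C(C)(C)C)OC1O
F2 | step 9 | keto lactol (C8 ketone restored, 1,3-dioxolan-4-ol retained) | C[C@@]1(C(=O)C(CO[Si](CC)(CC)CC)=C(C)C#C/C=C/CO[Si](CC)(CC)CC)O[C@@H](C(C)(C)C)OC1O
F3 | step 9 | anomeric acetate of the keto lactol | C[C@@]1(C(=O)C(CO[Si](CC)(CC)CC)=C(C)C#C/C=C/CO[Si](CC)(CC)CC)O[C@@H](C(C)(C)C)OC1OC(C)=O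
F4 | step 9 | cis-fused cyclohexenone bearing the O6/O7 pivaldehyde acetal | C[C@@]12O[C@@H](C(C)(C)C)O[C@@H]1CC(C#C/C=C/CO[Si](CC)(CC)CC)=C(CO[Si](CC)(CC)CC)C2=O
F5 | step 9 | (5R,6R)-5,6-dihydroxy-6-methyl-2-[(triethylsilyloxy)methyl]-3-[(E)-5-(triethylsilyloxy)pent-3-en-1-ynyl]cyclohex-2-en-1-one | C[C@@]1(O)[C@H](O)CC(C#C/C=C/CO[Si](CC)(CC)CC)=C(CO[Si](CC)(CC)CC)C1=O
F6 | step 9 | (R)-2-hydroxy-2-methyl-4-[(triethylsilyloxy)methyl]-5-[(E)-5-(triethylsilyloxy)pent-3-en-1-ynyl]cyclohex-4-ene-1,3-dione | C[C@@]1(O)C(=O)CC(C#C/C=C/CO[Si](CC)(CC)CC)=C(CO[Si](CC)(CC)CC)C1=O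
F7 | step 4 | (2R,5S)-2-tert-butyl-5-[(E)-2,3-diiodobut-2-enoyl]-5-methyl-1,3-dioxolan-4-one | C[C@@]1(C(=O)/C(I)=C(\I)C)O[C@@H](C(C)(C)C)OC1=O
F8 | step 4 | (2R,5S)-2-tert-butyl-5-{(6E)-2-iodo-3-methyl-8-(triethylsilyloxy)octa-2,6-dien-4-ynoyl}-5-methyl-1,3-dioxolan-4-one | C[C@@]1(C(=O)/C(I)=C(\C#C/C=C/CO[Si](CC)(CC)CC)C)O[C@@H](C(C)(C)C)OC1=O
F9 | step 11 | (1R)-1-methyl-2,6-dioxo-4-[(E)-2-oxo-5-(triethylsilyloxy)pent-3-enyl]-3-[(triethylsilyloxy)methyl]cyclohex-3-en-1-yl 2,4-bis[(tert-butyldimethylsilyl)oxy]-6-methylbenzoate | C[C@@]1(OC(=O)c2c(C)cc(O[Si](C)(C)C(C)(C)C)cc2O[Si](C)(C)C(C)(C)C)C(=O)CC(CC(=O)/C=C/CO[Si](CC)(CC)CC)=C(CO[Si](CC)(CC)CC)C1=O
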